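**Retrosynthetic overview**

- The target is the 3-O-aryl ether that joins two isofraxidin units. The pyranone ring of coumarin A is cut at C3–C4 and O1–C2, giving a 2-hydroxybenzaldehyde and the O7-acetic acid of isofraxidin, which supplies coumarin B intact.
- The plan rests on ring A of coumarin A: C6, C7, C8 and C8a all carry oxygen. These four adjacent carbons are the four ring carbons of a squarate; C5 and C4a come from a 3-silyloxypropenyl group whose CH2O carbon becomes C4.
- The benzene ring is closed (bond C8a–C4a) by thermal ring expansion of a 4-alkenyl-4-methoxycyclobutenone. That ketone is reached from dimethyl squarate by vinyllithium addition, O-methylation and exchange of the single vinylogous-ester methoxy group (the future O7) for benzyloxy. This replaces a squarate monoacetal detour, whose preparation and late acid hydrolysis are less secure.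
- Ring order: benzene ring A of coumarin A (step 5), then its pyranone ring (step 10), then O7 debenzylation.

Key step: step 5

Remark: isofraxidin, dimethyl squarate and tert-butyl bromoacetate are taken as catalogue compounds. The cyclobutenones are racemic; their one stereocentre vanishes in step 5, and the target has none.

**Route**

Step 1
Reactants: 1 propargyl alcohol
Product: 2 triisopropyl(prop-2-yn-1-yloxy)silane
Conditions: TIPSCl, imidazole, CH2Cl2, 0 °C to rt
Reagents that add atoms: triisopropylsilyl chloride, CC(C)[Si](Cl)(C(C)C)C(C)C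
Why: Standard silylation of a primary alcohol; the bulky silyl ether survives organolithium, alkoxide and 110 °C.

Step 2
Reactants: 2 triisopropyl(prop-2-yn-1-yloxy)silane
Product: 4 (E)-(3-iodoprop-2-enyloxy)triisopropylsilane, via alkenylzirconocene chloride 3 (not isolated)
Conditions: Cp2Zr(H)Cl, THF, rt; then I2, 0 °C
Reagents that add atoms: iodine, II
Why: Syn hydrozirconation puts zirconium on the terminal carbon and iodinolysis of the C–Zr bond goes with retention, which fixes the E geometry (Schwartz hydrozirconation–iodination).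

Step 3
Reactants: 4 (E)-(3-iodoprop-2-enyloxy)triisopropylsilane; 5 dimethyl squarate
Product: 8 racemic 2,3,4-trimethoxy-4-[(E)-3-(triisopropylsilyloxy)prop-1-enyl]cyclobut-2-en-1-one, via vinyllithium 6 (not isolated), via lithium alkoxide 7 (not isolated)
Conditions: t-BuLi (2 equiv), Et2O, −78 °C; then 5, THF, −78 °C; then MeOTf, −78 to 0 °C
Reagents that add atoms: methyl trifluoromethanesulfonate, COS(=O)(=O)C(F)(F)F
Why: Iodine–lithium exchange with retention of geometry, 1,2-addition of the vinyllithium to one of the two equivalent squarate carbonyls and O-methylation of the tertiary alkoxide in the same flask; the new quaternary centre forms as a racemate, needs no control and is destroyed in step 5.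

Step 4
Reactants: 8 racemic 2,3,4-trimethoxy-4-[(E)-3-(triisopropylsilyloxy)prop-1-enyl]cyclobut-2-en-1-one; 9 benzyl alcohol
Product: 10 racemic 3-(benzyloxy)-2,4-dimethoxy-4-[(E)-3-(triisopropylsilyloxy)prop-1-enyl]cyclobut-2-en-1-one
Conditions: BnOH (15 equiv), NaH (0.2 equiv), THF, 0 °C to rt
Reagents that add atoms: none
Why: Base-catalysed transetherification of a vinylogous ester by conjugate addition–elimination: benzyloxide can add only at C3, the β-carbon of the enone, so only that methoxy group is replaced, and the excess of benzyl alcohol pulls the near-thermoneutral equilibrium towards 10.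

Step 5
Reactants: 10 racemic 3-(benzyloxy)-2,4-dimethoxy-4-[(E)-3-(triisopropylsilyloxy)prop-1-enyl]cyclobut-2-en-1-one
Product: 13 3-(benzyloxy)-2,4-dimethoxy-6-[(triisopropylsilyloxy)methyl]phenol, via dienylketene 11 (not isolated), via cyclohexadienone 12 (not isolated)
Conditions: PhMe (degassed, ca. 0.02 M), 110 °C
Reagents that add atoms: none
Why: Heating should open the cyclobutenone by a conrotatory four-electron electrocyclic cleavage of the C1–C4 bond in which the C4 methoxy group turns outward and the alkenyl group inward, so that dienylketene 11 has its alkene beside the ketene. The ketene carbon then bonds to the alkene terminus in a disrotatory six-electron electrocyclization that closes the six-membered carbocycle (the C8a–C4a bond of ring A), and dienone 12 tautomerizes irreversibly to phenol 13. The closest known reaction type is the thermal ring expansion of squarate-derived 4-alkenyl- and 4-aryl-4-alkoxycyclobutenones to hydroquinone monoethers. The only stereocentre formed, C6 of dienone 12, is transient and is erased on aromatization, as is the racemic C4 centre of 10 on ring opening. The step needs inward rotation of the alkenyl group and no interception of the ketene: the oxygen donor at C4 secures the first, a ketene formed with the wrong rotation can revert by ring closure, and the intramolecular closure in dilute aprotic solution should outrun bimolecular trapping. The substitution pattern is fixed by 10: the carbonyl oxygen becomes the C8a phenol, the C2 methoxy becomes C8-OMe, the C3 benzyloxy becomes C7-OBn and the C4 methoxy becomes C6-OMe.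

Step 6
Reactants: 13 3-(benzyloxy)-2,4-dimethoxy-6-[(triisopropylsilyloxy)methyl]phenol
Product: 14 3-(benzyloxy)-6-(hydroxymethyl)-2,4-dimethoxyphenol
Conditions: Bu4NF, AcOH, THF, 0 °C to rt
Reagents that add atoms: none
Why: Fluoride cleavage of the silyl ether, buffered with acetic acid so that the electron-rich phenol is not held as its air-sensitive phenoxide.

Step 7
Reactants: 14 3-(benzyloxy)-6-(hydroxymethyl)-2,4-dimethoxyphenol
Product: 15 4-(benzyloxy)-2-hydroxy-3,5-dimethoxybenzaldehyde
Conditions: MnO2 (activated, excess), CH2Cl2, rt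
Reagents that add atoms: none
Why: Activated MnO2 oxidizes the benzylic alcohol selectively and stops at the hydrogen-bonded salicylaldehyde.

Step 8
Reactants: 16 isofraxidin; 17 tert-butyl bromoacetate
Product: 18 tert-butyl 2-[(6,8-dimethoxy-2-oxo-2H-chromen-7-yl)oxy]acetate
Conditions: K2CO3, DMF, rt
Reagents that add atoms: none
Why: Williamson O-alkylation of the acidic 7-hydroxy group by an α-bromo ester under carbonate conditions that leave the lactone closed.

Step 9
Reactants: 18 tert-butyl 2-[(6,8-dimethoxy-2-oxo-2H-chromen-7-yl)oxy]acetate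
Product: 19 2-[(6,8-dimethoxy-2-oxo-2H-chromen-7-yl)oxy]acetic acid
Conditions: TFA, CH2Cl2, rt
Reagents that add atoms: none
Why: Acidolysis of the tert-butyl ester with loss of isobutene, which avoids the basic hydrolysis that would open the lactone.

Step 10
Reactants: 15 4-(benzyloxy)-2-hydroxy-3,5-dimethoxybenzaldehyde; 19 2-[(6,8-dimethoxy-2-oxo-2H-chromen-7-yl)oxy]acetic acid
Product: 21 7-(benzyloxy)-3-[(6,8-dimethoxy-2-oxo-2H-chromen-7-yl)oxy]-6,8-dimethoxy-2H-chromen-2-one, via aryl ester 20 (not isolated)
Conditions: DCC, DMAP (cat.), CH2Cl2, 0 °C to rt; then DBU, MeCN, 60 °C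
Reagents that add atoms: none
Why: Steglich esterification of the phenol, then base-mediated intramolecular aldol condensation of the aryloxyacetate α-carbon onto the ortho aldehyde and dehydration (Perkin-type coumarin synthesis through the O-acyl salicylaldehyde), which closes the pyranone ring with the aryloxy group at C3.

Step 11
Reactants: 21 7-(benzyloxy)-3-[(6,8-dimethoxy-2-oxo-2H-chromen-7-yl)oxy]-6,8-dimethoxy-2H-chromen-2-one
Product: 22 7-hydroxy-3-[(6,8-dimethoxy-2-oxo-2H-chromen-7-yl)oxy]-6,8-dimethoxy-2H-chromen-2-one (CNP0278842.0)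
Conditions: BCl3, C6HMe5, CH2Cl2, −78 °C
Reagents that add atoms: none
Why: Low-temperature Lewis acid cleavage of the aryl benzyl ether with pentamethylbenzene as a non-basic benzyl cation scavenger, which should spare the methyl ethers, the diaryl ether, both lactones and both pyranone double bonds that hydrogenolysis could reduce.

**Compound list**

1 | propargyl alcohol | C#CCO | starting material
2 | triisopropyl(prop-2-yn-1-yloxy)silane | C#CCO[Si](C(C)C)(C(C)C)C(C)C | intermediate
3 | chlorobis(cyclopentadienyl)[(E)-3-(triisopropylsilyloxy)prop-1-enyl]zirconium | Cl[Zr](/C=C/CO[Si](C(C)C)(C(C)C)C(C)C)(C1C=CC=C1)C1C=CC=C1 | intermediate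
4 | (E)-(3-iodoprop-2-enyloxy)triisopropylsilane | I/C=C/CO[Si](C(C)C)(C(C)C)C(C)C | intermediate
5 | dimethyl squarate (3,4-dimethoxycyclobut-3-ene-1,2-dione) | COC1=C(OC)C(=O)C1=O | starting material
6 | (E)-3-(triisopropylsilyloxy)prop-1-enyllithium | [Li]/C=C/CO[Si](C(C)C)(C(C)C)C(C)C | intermediate
7 | lithium 2,3-dimethoxy-4-oxo-1-[(E)-3-(triisopropylsilyloxy)prop-1-enyl]cyclobut-2-en-1-olate (racemic) | [Li+].[O-]C1(/C=C/CO[Si](C(C)C)(C(C)C)C(C)C)C(OC)=C(OC)C1=O | intermediate
8 | racemic 2,3,4-trimethoxy-4-[(E)-3-(triisopropylsilyloxy)prop-1-enyl]cyclobut-2-en-1-one | COC1=C(OC)C(OC)(/C=C/CO[Si](C(C)C)(C(C)C)C(C)C)C1=O | intermediate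
9 | benzyl alcohol | OCc1ccccc1 | starting material
10 | racemic 3-(benzyloxy)-2,4-dimethoxy-4-[(E)-3-(triisopropylsilyloxy)prop-1-enyl]cyclobut-2-en-1-one | COC1=C(OCc2ccccc2)C(OC)(/C=C/CO[Si](C(C)C)(C(C)C)C(C)C)C1=O | intermediate
11 | (3Z,5E)-3-(benzyloxy)-2,4-dimethoxy-7-(triisopropylsilyloxy)hepta-1,3,5-trien-1-one (dienylketene) | O=C=C(OC)/C(OCc1ccccc1)=C(OC)\C=C\CO[Si](C(C)C)(C(C)C)C(C)C | intermediate
12 | racemic 3-(benzyloxy)-2,4-dimethoxy-6-[(triisopropylsilyloxy)methyl]cyclohexa-2,4-dien-1-one | O=C1C(OC)=C(OCc2ccccc2)C(OC)=CC1CO[Si](C(C)C)(C(C)C)C(C)C | intermediate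
13 | 3-(benzyloxy)-2,4-dimethoxy-6-[(triisopropylsilyloxy)methyl]phenol | COc1cc(CO[Si](C(C)C)(C(C)C)C(C)C)c(O)c(OC)c1OCc1ccccc1 | intermediate
14 | 3-(benzyloxy)-6-(hydroxymethyl)-2,4-dimethoxyphenol | COc1cc(CO)c(O)c(OC)c1OCc1ccccc1 | intermediate
15 | 4-(benzyloxy)-2-hydroxy-3,5-dimethoxybenzaldehyde | COc1cc(C=O)c(O)c(OC)c1OCc1ccccc1 | intermediate
16 | isofraxidin (7-hydroxy-6,8-dimethoxy-2H-chromen-2-one) | COc1cc2ccc(=O)oc2c(OC)c1O | starting material
17 | tert-butyl bromoacetate | CC(C)(C)OC(=O)CBr | starting material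
18 | tert-butyl 2-[(6,8-dimethoxy-2-oxo-2H-chromen-7-yl)oxy]acetate | COc1cc2ccc(=O)oc2c(OC)c1OCC(=O)OC(C)(C)C | intermediate
19 | 2-[(6,8-dimethoxy-2-oxo-2H-chromen-7-yl)oxy]acetic acid | COc1cc2ccc(=O)oc2c(OC)c1OCC(=O)O | intermediate
20 | 3-(benzyloxy)-6-formyl-2,4-dimethoxyphenyl 2-[(6,8-dimethoxy-2-oxo-2H-chromen-7-yl)oxy]acetate | COc1cc(C=O)c(OC(=O)COc2c(OC)cc3ccc(=O)oc3c2OC)c(OC)c1OCc1ccccc1 | intermediate
21 | 7-(benzyloxy)-3-[(6,8-dimethoxy-2-oxo-2H-chromen-7-yl)oxy]-6,8-dimethoxy-2H-chromen-2-one | COc1cc2cc(Oc3c(OC)cc4ccc(=O)oc4c3OC)c(=O)oc2c(OC)c1OCc1ccccc1 | intermediate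
22 | 7-hydroxy-3-[(6,8-dimethoxy-2-oxo-2H-chromen-7-yl)oxy]-6,8-dimethoxy-2H-chromen-2-one (CNP0278842.0) | COc1cc2cc(Oc3c(OC)cc4ccc(=O)oc4c3OC)c(=O)oc2c(OC)c1O | target

**Step count**

Total: 11 steps. Longest linear sequence: 9 steps (steps 1 to 7, then 10 and 11, from propargyl alcohol).

**Steps most likely to fail**

Step 4. The exchange may stall at a statistical mixture, or the alkoxide may attack the ring carbonyl and cleave the strained ring instead of adding at C3. The fallback sets out from dimethyl squarate 5 and avoids any alkoxide on the cyclobutenone. One methoxy group is exchanged at the dione stage, where alkoxide exchange is routine (BnOH, NaH, 1 equiv each, THF, 0 °C), to give 3-(benzyloxy)-4-methoxycyclobut-3-ene-1,2-dione F1. Vinyllithium 6, made from 4 as in step 3, is added and the alkoxide is trapped with MeOTf. Attack at the carbonyl next to the benzyloxy carbon gives 10; attack at the other carbonyl gives the regioisomer, racemic 2-(benzyloxy)-3,4-dimethoxy-4-[(E)-3-(triisopropylsilyloxy)prop-1-enyl]cyclobut-2-en-1-one F2. The two are separated by chromatography and the route is rejoined at 10, at the cost of about half the material.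

Step 10. Acylation of the hindered, hydrogen-bonded phenol may be slow, and the α-aryloxy ester may enolize too sluggishly, so that ester cleavage competes with ring closure. The fallback sets out from isofraxidin 16 and forms the C3–C4 bond by olefination instead. Insertion of the carbene from triethyl diazophosphonoacetate into the 7-OH bond (Rh2(OAc)4 cat., PhMe, 80 °C) gives ethyl 2-(diethoxyphosphoryl)-2-[(6,8-dimethoxy-2-oxo-2H-chromen-7-yl)oxy]acetate F3. Horner–Wadsworth–Emmons reaction with aldehyde 15 (NaH, 2.2 equiv, THF) gives mainly ethyl (Z)-3-[4-(benzyloxy)-2-hydroxy-3,5-dimethoxyphenyl]-2-[(6,8-dimethoxy-2-oxo-2H-chromen-7-yl)oxy]prop-2-enoate F4. Photochemical (365 nm) or thermal (PhNEt2, reflux) alkene isomerization with lactonization then returns the route at 21.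

Step 5. The dienylketene may be diverted by dimerization or by adventitious nucleophiles, or the very electron-rich phenol may be lost by oxidation at 110 °C. The fallback sets out from isofraxidin 16 and reaches the same aldehyde by degradation. O-Benzylation (BnBr, K2CO3, DMF) gives 7-(benzyloxy)-6,8-dimethoxy-2H-chromen-2-one F5. Ozonolysis of its C3–C4 double bond (O3, CH2Cl2, −78 °C; then Me2S) gives 3-(benzyloxy)-6-formyl-2,4-dimethoxyphenyl 2-oxoacetate F6. Methanolysis of this aryl ester (K2CO3, MeOH, 0 °C) returns the route at 15.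

**Further compounds**

F1 | step 4 | 3-(benzyloxy)-4-methoxycyclobut-3-ene-1,2-dione | COC1=C(OCc2ccccc2)C(=O)C1=O
F2 | step 4 | racemic 2-(benzyloxy)-3,4-dimethoxy-4-[(E)-3-(triisopropylsilyloxy)prop-1-enyl]cyclobut-2-en-1-one | O=C1C(OCc2ccccc2)=C(OC)C1(OC)/C=C/CO[Si](C(C)C)(C(C)C)C(C)C
F3 | step 10 | ethyl 2-(diethoxyphosphoryl)-2-[(6,8-dimethoxy-2-oxo-2H-chromen-7-yl)oxy]acetate | CCOC(=O)C(Oc1c(OC)cc2ccc(=O)oc2c1OC)P(=O)(OCC)OCC
F4 | step 10 | ethyl (Z)-3-[4-(benzyloxy)-2-hydroxy-3,5-dimethoxyphenyl]-2-[(6,8-dimethoxy-2-oxo-2H-chromen-7-yl)oxy]prop-2-enoate | CCOC(=O)/C(Oc1c(OC)cc2ccc(=O)oc2c1OC)=C/c1cc(OC)c(OCc2ccccc2)c(OC)c1O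
F5 | step 5 | 7-(benzyloxy)-6,8-dimethoxy-2H-chromen-2-one | COc1cc2ccc(=O)oc2c(OC)c1OCc1ccccc1
F6 | step 5 | 3-(benzyloxy)-6-formyl-2,4-dimethoxyphenyl 2-oxoacetate | COc1cc(C=O)c(OC(=O)C=O)c(OC)c1OCc1ccccc1
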